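(The numbers in the tables are calculated for substances that don't exist; scatter was added.)

Over 6.0 h, five recipes for one charge, each ending at 70 °C, differ in how starting material or reagent goes in and in whether the first 80 min pass at 40 °C.

| flask | starting material | reagent | protic impurity | temperature | remark | time |
|---|---|---|---|---|---|---|
| gamma | 0.16 M | 1.1 equiv | 8 mM | 55 °C | run made earlier |  |
| epsilon | 0.16 M | 1.1 equiv | 4 mM | 70 °C | run made earlier |  |
| zeta | 0.16 M | 1.1 equiv | 16 mM | 55 °C | run made earlier |  |
| Tuesday's | 0.16 M (fed, over 80 min) | 1.10 equiv | 8.00 mM | 70 °C | all else is in the flask from the start; the feed brings no volume worth counting | 6.0 h |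
| Sunday's | 0.16 M | 1.10 equiv (in portions, 3, over 80 min) | 8.00 mM | 70 °C | first portion at the start, last at 80 min | 6.0 h |
| Monday's | 0.16 M | 1.10 equiv | 8.00 mM |  | everything together at the start at 40 °C, warmed to 70 °C at 80 min | 6.0 h |
| Friday's | 0.16 M | 1.10 equiv (fed, over 80 min) | 8.00 mM |  | the addition at 40 °C, then warmed to 70 °C; the feed brings no volume worth counting | 6.0 h |
| Wednesday's | 0.16 M | 1.10 equiv | 8.00 mM | 70 °C | everything together at the start | 6.0 h |

| run | time / h | product / % | starting material / % |
|---|---|---|---|
| gamma | 0.500 | 2 | 85 |
| gamma | 1.00 | 9 | 81 |
| gamma | 2.00 | 10 | 71 |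
| gamma | 4.00 | 17 | 48 |
| gamma | 8.00 | 30 | 29 |
| epsilon | 1.00 | 22 | 45 |
| epsilon | 2.00 | 38 | 25 |
| epsilon | 3.00 | 45 | 12 |
| epsilon | 4.00 | 47 | 11 |
| epsilon | 5.00 | 48 | 2 |
| zeta | 0.833 | 2 | 73 |
| zeta | 1.33 | 11 | 67 |
| zeta | 3.00 | 16 | 53 |
| zeta | 5.00 | 22 | 37 |
| zeta | 10.0 | 34 | 22 |

(standard deviation of a reading: 2 percentage points)

- a reading of starting material is of its free form alone

1. the flask that comes out highest in amount of product, in percent of the starting material charged, or "all alike" when all lie within 1.5 percentage points (Tuesday's / Sunday's / Monday's / Friday's / Wednesday's / all alike)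
2. product at the end, in percent of the starting material charged, Tuesday's
3. product at the end, in percent of the starting material charged, Sunday's
4. product at the end, in percent of the starting material charged, Monday's
5. product at the end, in percent of the starting material charged, Friday's
6. product at the end, in percent of the starting material charged, Wednesday's

In the first instants the protic impurity is the small thing. If each molecule of it takes one of starting material, a flask at 8.00 mM pays a correction of 5.00 % of the charge, whatever the recipe. The gamma run, at the same 8 mM, shows more going early than that correction: at 0.500 h free starting material reads 85 % with product at 2 %, and a reading of starting material counts its free form alone.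

In the middle, the epsilon run at 70 °C shows free starting material falling from 45 % at 1.00 h to 12 % at 3.00 h, while product climbs from 22 % to 45 %.

At the end of that run, at 5.00 h, free starting material reads 2 % and product 48 %. Its own correction is 2.50 %. Take that and the free remainder from the charge, and the part of the rest that appears as product is the product share, a selectivity, read here as 0.503. The last zeta reading gives 0.500. In the epsilon run the other half of that rest is not seen as free starting material or product.

The reckoning made here for Wednesday's multiplies the share by the charge less the correction and the epsilon remainder, which gives 46.8 %. The gamma, epsilon and zeta runs each stand at 1.1 equiv, so the share is a reading at that one reagent level.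

The forecast gives 46 % for Wednesday's, close to that reckoning but not the same number, and also 46 % for Sunday's, 46 % for Monday's, 46 % for Friday's and 53 % for Tuesday's, which it names highest. Its ground: “Feeding starting material should help modestly, while the reagent and temperature changes should do little.”

Sunday's comes out highest at 57.2 %, which is 11 percentage points above the forecast, against 48.8 % for Tuesday's, 47.3 % for Monday's, 47.9 % for Friday's and 49.7 % for Wednesday's.

    starting material → product (k = 0.360 h⁻¹, Ea = 99.0 kJ mol⁻¹)
    starting material + reagent ⇌ intermediate A (K = 9.70 M⁻¹, k = 0.190 M⁻¹ h⁻¹, Ea = 80.0 kJ mol⁻¹, ΔH = 49.0 kJ mol⁻¹)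
    starting material + protic impurity → quenched substrate (k = 54.0 M⁻¹ h⁻¹, Ea = 49.0 kJ mol⁻¹)
    starting material + reagent ⇌ intermediate B (K = 170 M⁻¹, k = 2.20 M⁻¹ h⁻¹, Ea = 79.0 kJ mol⁻¹, ΔH = −12.0 kJ mol⁻¹)
    (constants at 70 °C)

Sunday's has 52.4 % of its whole reagent charge free at 1.33 h, just before the last portion goes in, where Tuesday's, with its reagent in from the start, has 83.9 % at the end of its feed. With the correction seen as 5.00 % of quenched substrate, Sunday's product share at the end is 0.620, higher than the epsilon reading. A neighbour of Monday's with 0.660 equiv of reagent ends with product at 57.2 % and starting material at 8.41 %, a product share of 0.661.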